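Which way does the target at 40 h go as the whole reagent charge climbs from 6.00 × 10⁻⁴ M to 0.0500 M on 0.010 M of substrate?

common to all: substrate 0.010 M

| run | reagent | remark | time |
|---|---|---|---|
| maple | 7.0 × 10⁻⁴ M (in portions, 4) | run made earlier; portions every 2.5 h |  |
| birch | 0.076 M (in portions, 4) | run made earlier; portions every 2.5 h |  |
| Saturday's | 6.00 × 10⁻⁴ M (in portions, 4) | the portions of reagent follow each other after 2.5 h, the first at the start | 40 h |
| Friday's | 0.00200 M (in portions, 4) | the portions of reagent follow each other after 2.5 h, the first at the start | 40 h |
| Tuesday's | 0.00600 M (in portions, 4) | the portions of reagent follow each other after 2.5 h, the first at the start | 40 h |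
| Wednesday's | 0.0200 M (in portions, 4) | the portions of reagent follow each other after 2.5 h, the first at the start | 40 h |
| Thursday's | 0.0500 M (in portions, 4) | the portions of reagent follow each other after 2.5 h, the first at the start | 40 h |

| run | time / h | target / % | substrate / % |
|---|---|---|---|
| maple | 1.50 | 0.7 | 99.0 |
| maple | 2.50 | 1.6 | 99.1 |
| maple | 4.00 | 2.3 | 97.6 |
| maple | 8.00 | 4.3 | 95.7 |
| maple | 12.0 | 5.8 | 93.6 |
| maple | 20.0 | 6.8 | 93.4 |
| birch | 1.50 | 30.1 | 26.6 |
| birch | 2.50 | 35.3 | 18.1 |
| birch | 4.00 | 40.6 | 0.4 |
| birch | 8.00 | 40.0 | 0 |
| birch | 12.0 | 40.5 | 0 |
| birch | 20.0 | 40.6 | 0 |

(readings scatter by 0.3 percentage points)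

- "hardly changes" means that all values lie within two and a half points (for a concentration: within two and a half percent of the largest)

1. amount of target at the end, in percent of the substrate charged for Saturday's, Friday's, Tuesday's, Wednesday's, Thursday's, in this order
2. the course of these numbers from the first flask to the last (falls, then rises / rises all the way / falls all the way / rises, then falls / hardly changes)

Turn the question round: for the target to rise all the way, extra reagent would have to keep paying up to Thursday's charge. The birch run shows what it pays at a large charge. With 0.076 M charged, substrate fell to 0% and target stayed flat at 40.6%, so missing substrate stands to target as 1.46. The maple run, from a charge worth 7.00% of the substrate, reached 6.8%, so the loss grows with reagent. Take it as proportional to [reagent], with one portion as the level. Dividing by birch's portion of 0.0190 M gives 77.0 /M, the side factor: missing substrate over target per molar of one portion, a selectivity factor.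

Treat the side path as a correction, and assume that it takes two reagent. With portion c, this reckoning estimates target as the lesser of two ceilings: the substrate ceiling 1/(1 + side factor × c), and the reagent ceiling, which is the charge as a fraction of the substrate over (1 + 2 × side factor × c). The lesser ceiling shows which is taken as the limiting reagent. On maple this gives 6.82%, though within a scatter of 0.3 percentage points the uncorrected charge passes too. The ceilings cross at a charge of 0.0119 M. In this reckoning, rising all the way would need that crossing above Thursday's charge, but 0.0500 M stands beyond it. So this reckoning gives 5.86%, 18.6%, 48.7%, 72.2% and 51.0%.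

The forecast, reading “a side path second order in reagent”, gives 6%, 18.5%, 48%, 68% and 55%, and its shape is rises, then falls. It differs from this reckoning at the top, lower on Wednesday's and higher on Thursday's.

The flasks give 5.81%, 18.1%, 46.1%, 65.5% and 48.8%: rises, then falls, turning at a reagent concentration of 0.014 M.

    2 reagent → homo dimer (k = 7.10 × 10⁻⁴ /M/s)
    substrate + reagent → target (k = 0.0110 /M/s)
    substrate + 2 reagent → side product (k = 1.30 /M²/s)

In Saturday's flask at 6.02 h, substrate went to target 57 times as fast as to side product, while the inverse of the side factor times one portion of that flask is 86.6. In Thursday's flask the side factor times one portion is 0.963, and at 40.0 h side product stood at 51.2% against target 48.8%, a ratio of 1.05.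

The numbers in the tables are simulated with constants of no real substance, and the scatter is random.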